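**Plan**

1. Retrosynthesis (eudesmane numbering): both esters come off last. The 3β,4α-diol is traced to the Δ3 olefin of eudesma-3,7(11)-dien-8-one. Ring A is then cut at C1–C2 and C3=C4, which frees a two-carbon vinyl unit (C2–C3) and leaves ring B with a CH2CO2H arm on C10 and an acetyl group on C5.
2. Enabling feature: C1 is a neopentyl methylene on quaternary C10 (inert to SN2, best made as a radical by decarboxylation). C4 is the carbonyl carbon of an acetyl group on C5. The two sit 1,4 and trans-diequatorial on ring B, so a vinylphosphonium linchpin can accept the C1 radical at C2 and return an ylide at C3 that closes on C4.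
3. Forward order: ring B is (R)-carvone. Conjugate vinylation and enolate alkylation set C5 and C10. A 1,2-carbonyl shift (C9 to C8) turns the carvone stereocentre into the isopropylidene. Ring A is then closed in the key step and oxidised.
4. Stereochemistry: C5 and C10 by relay from the carvone stereocentre (anti addition, then anti alkylation). C4 by osmylation of the Δ3 olefin on the face opposite the C10 methyl. C3 by axial hydride delivery to the 3-ketone. The Z olefin comes from angelic acid.

Key step: step 6

Remark: α is the face opposite the C10 methyl group; the ester in the target SMILES is the (Z)-2-methylbut-2-enoate (angelate); ring B carbons keep their eudesmane numbers (C5–C10) in all intermediates.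

**Step 1**
Reactants: 1 (R)-(−)-carvone; 2 vinylmagnesium bromide; 3 methyl bromoacetate
Product: 5 methyl 2-[(1S,4R,6S)-6-ethenyl-1-methyl-2-oxo-4-(prop-1-en-2-yl)cyclohexyl]acetate, via bromomagnesium enolate 4 (not isolated)
Conditions: 2, CuBr·SMe2 (10 mol%), THF, −40 °C; then 3, HMPA, −40 to 0 °C
Reagents that add atoms: none
Why: Copper-catalysed conjugate addition of the vinyl Grignard reagent should occur anti to the isopropenyl group (axial attack on the half-chair), and C-alkylation of the resulting tetrasubstituted enolate by the reactive α-bromo ester should occur anti to the new vinyl group, so that C5 and the quaternary C10 are set in one tandem conjugate addition–enolate alkylation.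

**Step 2**
Reactants: 5 methyl 2-[(1S,4R,6S)-6-ethenyl-1-methyl-2-oxo-4-(prop-1-en-2-yl)cyclohexyl]acetate
Product: 7 methyl 2-[(1S,3S,4S,6S)-6-ethenyl-3-hydroxy-1-methyl-2-oxo-4-(prop-1-en-2-yl)cyclohexyl]acetate, via potassium enolate 6 (not isolated)
Conditions: KN(SiMe3)2, THF, −78 °C; 2-(phenylsulfonyl)-3-phenyloxaziridine, −78 °C; AcOH
Reagents that add atoms: 2-(phenylsulfonyl)-3-phenyloxaziridine, O=S(=O)(c1ccccc1)N1OC1c1ccccc1
Why: Only C8 carries enolisable hydrogens next to the ketone (C10 is quaternary) and the ester α-hydrogens are far less acidic, so the enolate should form regiospecifically and be hydroxylated by the N-sulfonyloxaziridine (Davis enolate oxidation) anti to the neighbouring isopropenyl group; this carbinol configuration is erased in step 3.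

**Step 3**
Reactants: 7 methyl 2-[(1S,3S,4S,6S)-6-ethenyl-3-hydroxy-1-methyl-2-oxo-4-(prop-1-en-2-yl)cyclohexyl]acetate
Product: 10 (3aS,4S,7aS)-4-ethenyl-3a-methyl-6-(propan-2-ylidene)hexahydro-1-benzofuran-2,7-dione (cis-fused γ-lactone), via transposed ketol 8 (not isolated), via isopropenyl lactone 9 (not isolated)
Conditions: NaOMe (0.3 equiv), MeOH, argon, 0 to 25 °C; AcOH
Reagents that add atoms: none
Why: Methoxide should equilibrate the α-ketol through its enediolate (α-ketol transposition of the Lobry de Bruyn–van Ekenstein type), and the equilibrium should drain to the 8-ketone because its 9-hydroxyl is trapped on the methyl ester as a γ-lactone and the isopropenyl group moves into conjugation (isopulegone-to-pulegone type shift); the cis lactone fusion at C9 is set under thermodynamic control by epimerisation next to the new ketone.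

**Step 4**
Reactants: 10 (3aS,4S,7aS)-4-ethenyl-3a-methyl-6-(propan-2-ylidene)hexahydro-1-benzofuran-2,7-dione
Product: 11 (3aS,4R,7aS)-4-acetyl-3a-methyl-6-(propan-2-ylidene)hexahydro-1-benzofuran-2,7-dione
Conditions: PdCl2 (10 mol%), CuCl (20 mol%), O2 (1 atm), DMF/H2O, 25 °C
Reagents that add atoms: water, O
Why: Wacker oxidation of the monosubstituted vinyl group should give the methyl ketone with Markovnikov regiochemistry, while the tetrasubstituted enone olefin does not compete for palladium and no stereocentre is formed or touched.

**Step 5**
Reactants: 11 (3aS,4R,7aS)-4-acetyl-3a-methyl-6-(propan-2-ylidene)hexahydro-1-benzofuran-2,7-dione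
Product: 12 2-[(1S,2R)-2-acetyl-1-methyl-5-oxo-4-(propan-2-ylidene)cyclohexyl]acetic acid
Conditions: SmI2, THF/MeOH, −78 °C; aq. HCl
Reagents that add atoms: none
Why: Divalent samarium should reduce the α-acyloxy enone to its ketyl, which expels the carboxylate from C9 (reductive cleavage of an α-heterosubstituted ketone), so that one operation deoxygenates C9 and frees the acetic acid arm; the isolated methyl ketone is not reduced at −78 °C without a polar additive and no stereocentre is formed.

**Step 6**
Reactants: 12 2-[(1S,2R)-2-acetyl-1-methyl-5-oxo-4-(propan-2-ylidene)cyclohexyl]acetic acid; 13 vinyltriphenylphosphonium bromide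
Product: 15 eudesma-3,7(11)-dien-8-one, via phosphorus ylide 14 (not isolated)
Conditions: 13 (1.5 equiv), 4CzIPN (3 mol%), Cs2CO3, DMSO, 450 nm LEDs, 25 °C
Reagents that add atoms: none
Why: Proposed new method: the caesium carboxylate of 12 is oxidised by the excited photocatalyst and loses CO2 to give the neopentyl-type primary radical at C1, which adds to the unsubstituted terminus (C2) of the electron-poor vinylphosphonium salt 13; the α-phosphonio radical at C3 is reduced by the reduced photocatalyst to the ylide 14 (radical–polar crossover), and the ylide carbon C3 then attacks the C4 acetyl carbonyl and the oxaphosphetane collapses to the C3=C4 olefin and Ph3PO. The closest known reaction types are the photoredox three-component olefination of carboxylic acids, vinylphosphonium salts and carbonyl compounds (intermolecular radical addition–Wittig sequence) and the Schweizer-type annulation of vinylphosphonium salts with nucleophiles that carry a ketone; the new element is that radical precursor and carbonyl sit in one molecule, so the sequence becomes a ring-forming [4+2]-type annulation. Ring A, the only ring made, is closed by 6-exo-trig addition of C3 to the exocyclic carbonyl carbon C4 followed by syn-cycloreversion. No stereocentre is created: C5 and C10 are carried from 12, and the position of the double bond (C3=C4, with C15 on C4) is fixed by the Wittig step. The step needs the ylide to choose C4 over the ring ketone C8, which is also 1,6 to C3; this is secured because olefination at C8 would give a bridgehead alkene in a bicyclo[3.3.1]nonene and because C8 is a hindered cross-conjugated carbonyl. It also needs olefination to outrun proton transfer from the acetyl group (which would also endanger C5) and addition of the carboxylate to 13, which the six-membered intramolecular closure and the excess of 13 should secure.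

**Step 7**
Reactants: 15 eudesma-3,7(11)-dien-8-one
Product: 16 3α,4α-dihydroxyeudesm-7(11)-en-8-one
Conditions: K2OsO2(OH)4 (2 mol%), N-methylmorpholine N-oxide, acetone/H2O, 25 °C
Reagents that add atoms: N-methylmorpholine N-oxide, C[N+]1([O-])CCOCC1; water, O
Why: Catalytic osmylation (Upjohn dihydroxylation) should take the electron-rich trisubstituted Δ3 olefin and leave the tetrasubstituted enone olefin, and should add from the α face, opposite the axial C10 methyl, which sets C4 (4α-OH, 4β-methyl) correctly and C3 as the 3α-alcohol to be corrected in steps 8 and 9.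

**Step 8**
Reactants: 16 3α,4α-dihydroxyeudesm-7(11)-en-8-one
Product: 17 4α-hydroxyeudesm-7(11)-ene-3,8-dione
Conditions: IBX, DMSO, 25 °C
Reagents that add atoms: none
Why: IBX oxidises the secondary hydroxyl of a 1,2-diol to the α-ketol without C–C cleavage at room temperature, and the tertiary 4α-hydroxyl cannot be oxidised, so only the C3 stereocentre is removed.

**Step 9**
Reactants: 17 4α-hydroxyeudesm-7(11)-ene-3,8-dione
Product: 18 3β,4α-dihydroxyeudesm-7(11)-en-8-one
Conditions: NaBH4, MeOH/CH2Cl2, −78 °C
Reagents that add atoms: none
Why: Borohydride reduction should deliver hydride axially from the α face of the saturated, α-hydroxy-activated C3 ketone (the equatorial path is blocked by the axial 4β-methyl), giving the equatorial 3β-alcohol, while the hindered cross-conjugated C8 enone is much slower at −78 °C.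

**Step 10**
Reactants: 18 3β,4α-dihydroxyeudesm-7(11)-en-8-one; 19 angelic acid
Product: 21 3β-angeloyloxy-4α-hydroxyeudesm-7(11)-en-8-one, via mixed anhydride 20 (not isolated)
Conditions: 19, 2,4,6-trichlorobenzoyl chloride, Et3N, toluene, 25 °C; then 18, toluene, 80 °C
Reagents that add atoms: none
Why: The mixed anhydride with the hindered 2,4,6-trichlorobenzoyl group transfers the angeloyl group on heating without a nucleophilic catalyst (Yamaguchi-type esterification), conditions that should keep the Z geometry, and only the equatorial secondary 3β-hydroxyl reacts while the tertiary 4α-hydroxyl stays free.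

**Step 11**
Reactants: 21 3β-angeloyloxy-4α-hydroxyeudesm-7(11)-en-8-one
Product: 22 3β-angeloyloxy-4α-acetoxyeudesm-7(11)-en-8-one (CNP0141494.1)
Conditions: Ac2O, Sc(OTf)3 (2 mol%), MeCN, −20 °C
Reagents that add atoms: acetic anhydride, CC(=O)OC(C)=O
Why: Sc(OTf)3-catalysed acylation with acetic anhydride esterifies hindered tertiary alcohols at low temperature without elimination (Lewis acid-catalysed acetylation), and these non-nucleophilic conditions should leave the angelate geometry and all stereocentres untouched.

**Compound list**

1 | (R)-(−)-carvone, (5R)-2-methyl-5-(prop-1-en-2-yl)cyclohex-2-en-1-one | CC1=CC[C@H](CC1=O)C(C)=C | starting material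
2 | vinylmagnesium bromide | C=C[Mg]Br | starting material
3 | methyl bromoacetate | COC(=O)CBr | starting material
4 | bromomagnesium enolate from anti conjugate addition of vinyl to 1 (vinyl trans to isopropenyl; O–C9=C10) | CC1=C(O[Mg]Br)C[C@H](C(C)=C)C[C@H]1C=C | intermediate
5 | methyl 2-[(1S,4R,6S)-6-ethenyl-1-methyl-2-oxo-4-(prop-1-en-2-yl)cyclohexyl]acetate (acetate arm trans to vinyl, vinyl trans to isopropenyl) | COC(=O)C[C@]1(C)C(=O)C[C@H](C(C)=C)C[C@H]1C=C | intermediate
6 | potassium enolate of 5 (O–C9=C8) | COC(=O)C[C@]1(C)C([O-])=C[C@H](C(C)=C)C[C@H]1C=C.[K+] | intermediate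
7 | methyl 2-[(1S,3S,4S,6S)-6-ethenyl-3-hydroxy-1-methyl-2-oxo-4-(prop-1-en-2-yl)cyclohexyl]acetate (hydroxyl trans to isopropenyl) | COC(=O)C[C@]1(C)C(=O)[C@@H](O)[C@H](C(C)=C)C[C@H]1C=C | intermediate
8 | transposed ketol, methyl 2-[6-ethenyl-2-hydroxy-1-methyl-3-oxo-4-(prop-1-en-2-yl)cyclohexyl]acetate (hydroxyl cis to the acetate arm) | COC(=O)C[C@]1(C)[C@H](O)C(=O)[C@H](C(C)=C)C[C@H]1C=C | intermediate
9 | isopropenyl lactone, cis-fused 4-ethenyl-3a-methyl-6-(prop-1-en-2-yl)hexahydro-1-benzofuran-2,7-dione | O=C1C[C@]2(C)[C@H](O1)C(=O)[C@H](C(C)=C)C[C@H]2C=C | intermediate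
10 | (3aS,4S,7aS)-4-ethenyl-3a-methyl-6-(propan-2-ylidene)hexahydro-1-benzofuran-2,7-dione (cis-fused γ-lactone) | O=C1C[C@]2(C)[C@H](O1)C(=O)C(=C(C)C)C[C@H]2C=C | intermediate
11 | (3aS,4R,7aS)-4-acetyl-3a-methyl-6-(propan-2-ylidene)hexahydro-1-benzofuran-2,7-dione | O=C1C[C@]2(C)[C@H](O1)C(=O)C(=C(C)C)C[C@H]2C(C)=O | intermediate
12 | 2-[(1S,2R)-2-acetyl-1-methyl-5-oxo-4-(propan-2-ylidene)cyclohexyl]acetic acid (acetyl trans to the acetic acid arm) | OC(=O)C[C@]1(C)CC(=O)C(=C(C)C)C[C@H]1C(C)=O | intermediate
13 | vinyltriphenylphosphonium bromide | C=C[P+](c1ccccc1)(c1ccccc1)c1ccccc1.[Br-] | starting material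
14 | phosphorus ylide, 12 minus CO2 extended at C1 by CH2–CH=PPh3 | C(=P(c1ccccc1)(c1ccccc1)c1ccccc1)CC[C@]1(C)CC(=O)C(=C(C)C)C[C@H]1C(C)=O | intermediate
15 | eudesma-3,7(11)-dien-8-one (5α-H, 10β-methyl) | CC1=CCC[C@]2(C)CC(=O)C(=C(C)C)C[C@@H]12 | intermediate
16 | 3α,4α-dihydroxyeudesm-7(11)-en-8-one | O[C@@H]1CC[C@]2(C)CC(=O)C(=C(C)C)C[C@H]2[C@]1(C)O | intermediate
17 | 4α-hydroxyeudesm-7(11)-ene-3,8-dione | O=C1CC[C@]2(C)CC(=O)C(=C(C)C)C[C@H]2[C@]1(C)O | intermediate
18 | 3β,4α-dihydroxyeudesm-7(11)-en-8-one | O[C@H]1CC[C@]2(C)CC(=O)C(=C(C)C)C[C@H]2[C@]1(C)O | intermediate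
19 | angelic acid, (Z)-2-methylbut-2-enoic acid | C/C=C(/C)C(=O)O | starting material
20 | (Z)-2-methylbut-2-enoic 2,4,6-trichlorobenzoic anhydride | C/C=C(/C)C(=O)OC(=O)c1c(Cl)cc(Cl)cc1Cl | intermediate
21 | 3β-angeloyloxy-4α-hydroxyeudesm-7(11)-en-8-one | C/C=C(/C)C(=O)O[C@H]1CC[C@]2(C)CC(=O)C(=C(C)C)C[C@H]2[C@]1(C)O | intermediate
22 | 3β-angeloyloxy-4α-acetoxyeudesm-7(11)-en-8-one (CNP0141494.1) | C/C=C(/C)C(=O)O[C@H]1CC[C@]2(C)CC(=O)C(=C(C)C)C[C@H]2[C@]1(C)OC(C)=O | target

Total step count: 11. Longest linear sequence: 11 steps, from 1.

**Steps most likely to fail**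

1. Step 6 (Proposed new method). The ylide may be protonated, by hydrogencarbonate or by the acetyl α-hydrogens, faster than it olefinates. The carboxylate may add to 13 in a polar background reaction. C5 may epimerise through the acetyl enolate. In each case ring A does not close, or closes on the wrong epimer. The fallback uses known chemistry and closes ring A by olefin metathesis instead of olefination. It sets out from 12: photoredox decarboxylative radical allylation with allyl phenyl sulfone should give the butenyl diketone F1 (C1–C2 bond). Chemoselective methylenation of the acetyl group (Ph3P=CH2, THF, 0 °C; the hindered cross-conjugated C8 ketone is left) should give the diene F2. Ring-closing metathesis with the second-generation Grubbs catalyst (CH2Cl2, 40 °C) should then form C3=C4, and the fallback returns to the route at 15.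

2. Step 3. The enediolate equilibrium may stall on the side of the starting ketol, or be diverted by oxidation of the enediolate to the 1,2-dione, so that lactonisation does not drain it. The fallback is a stepwise redox transposition. It sets out from 7: NaBH4 (MeOH, 0 °C) should reduce the C9 ketone, and the 9-hydroxyl should close on the ester to give the hydroxy lactone F3. Dess–Martin oxidation of the free 8-hydroxyl should give the keto lactone 9, now isolated. DBU (toluene, 25 °C) should then move the olefin into conjugation, and the fallback returns to the route at 10.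

3. Step 10. Forcing acylation of the hindered carbinol next to the quaternary C4 may erode the Z geometry of the angelate (isomerisation to the tiglate) or fail to acylate. The fallback builds the Z olefin on the ester instead of transferring it. It sets out from 18: DCC/DMAP coupling of the 3β-hydroxyl with 2-(diphenoxyphosphoryl)propanoic acid should give the phosphonate ester F4. Z-selective Horner–Wadsworth–Emmons olefination with acetaldehyde (NaI, DBU, THF, −78 to 0 °C) should then give the angelate, and the fallback returns to the route at 21.

**Further compounds**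

F1 | step 6 | 4-[(1R,2R)-2-acetyl-1-methyl-5-oxo-4-(propan-2-ylidene)cyclohexyl]but-1-ene (butenyl diketone) | C=CCC[C@]1(C)CC(=O)C(=C(C)C)C[C@H]1C(C)=O
F2 | step 6 | (4S,5R)-5-(but-3-en-1-yl)-5-methyl-4-(prop-1-en-2-yl)-2-(propan-2-ylidene)cyclohexan-1-one (diene for ring closure) | C=CCC[C@]1(C)CC(=O)C(=C(C)C)C[C@H]1C(C)=C
F3 | step 3 | cis-fused 4-ethenyl-7-hydroxy-3a-methyl-6-(prop-1-en-2-yl)hexahydro-1-benzofuran-2-one (hydroxy lactone, 7-OH trans to isopropenyl) | O=C1C[C@]2(C)[C@H](O1)[C@@H](O)[C@H](C(C)=C)C[C@H]2C=C
F4 | step 10 | 3β-[2-(diphenoxyphosphoryl)propanoyloxy]-4α-hydroxyeudesm-7(11)-en-8-one | CC(C(=O)O[C@H]1CC[C@]2(C)CC(=O)C(=C(C)C)C[C@H]2[C@]1(C)O)P(=O)(Oc1ccccc1)Oc1ccccc1
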